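## Structural features

The target is a daucane sesquiterpenoid ester: a cyclopentane (C1–C5) trans-fused along the C1–C5 bond to a cycloheptane (C1, C10, C9, C8, C7, C6, C5), with an oxirane fused to the seven-membered ring at C8–C9. C1 is a quaternary carbon carrying the angular methyl (its face is called β), C5 carries the α hydrogen, and C4 is a fully substituted carbinol carbon with an α isopropyl group and a β oxygen that is esterified by 4-hydroxy-3-methoxybenzoic acid. C6 bears a free α hydroxyl, C8 a methyl group, and the epoxide oxygen bridges C8 and C9 on the α face. The six stereocentres form two groups, C4–C5–C1 with C6 next to C5, and C8–C9 across the ring. The fragile groups are the trisubstituted epoxide (acid), the tertiary aryl ester lying 1,3 to a free secondary hydroxyl (acyl shift to O6 under base), and the free phenol (base, oxidants). The real difficulties are the acylation of the crowded tertiary O4 while O6 stays free, the absolute configuration of the quaternary C1, and the placing of two oxygens on the α face at C6 and C9. The feature the key step exploits is that O6 and O9 are cis and 1,4-related across C7–C8 within the seven-membered ring, which is the imprint of dioxygen added across a C6=C7–C8=C9 diene.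

## Logic of the disconnections

24 to 23: only the phenolic O–H is changed, to an O–Si bond. The phenol has to be masked during alkoxide acylation and the oxidations. The forward step must free it without base-induced acyl shift from O4 to O6 and without touching the oxirane, hence buffered fluoride.

23 to 22: the C8–O and C9–O bonds of the oxirane are cut. The epoxide is the most acid-sensitive group and is therefore made last but one. The simplification is the loss of two stereocentres and one ring. The forward step must deliver oxygen to the α face of C8=C9, which the 6α hydroxyl (homoallylic) and the β angular methyl both favour.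

22 to 19 to 18: the C7–H bond and the C8=C9 double bond are traced back to a C9 carbonyl conjugated with C7=C8, through the sulfonylhydrazone. This converts the oxidation pattern that dioxygen leaves (oxygen at C6 and C9) into that of the target (oxygen at C6, alkene at C8–C9) in two operations and without a new stereocentre. The demand is clean 1,2-hydride addition to C=N in the presence of a free hydroxyl and an aryl ester.

18 to 17: O6 and O9 are reconnected as a peroxide bridge; the γ-hydroxy enone is the base-isomerised form of the endoperoxide. The gain is that both oxygens come from one reagent and are differentiated in one step. The demand is that base removes H9 and not H6.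

17 to 16: the C6–O and C9–O bonds are cut together (retro-[4+2]), giving a cyclohepta-1,3-diene and dioxygen. One ring and two stereocentres disappear. The forward step needs α-face attack and cycloaddition in preference to the ene reaction.

16 to 11 and 14: the acyl C–O4 bond is cut. Acylating at this stage, where O4 is the only hydroxyl in the molecule, removes the later need to protect and unmask O6. It also puts a bulky group on the β face next to C6, which helps steps 8 and 9. The demand is acylation of a hindered tertiary alkoxide.

14 to 13 to 12: the acid chloride is traced to the doubly silylated acid and then to the free hydroxy acid; the silyl ester is the latent acid chloride and the silyl ether the phenol mask.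

11 to 9 and 10: the C4–isopropyl bond is cut. The carbonyl at C4 is the oxygen that ends in the ester. The nucleophile must enter from the α face and must not enolise the doubly activated C5–H.

9 to 6 and 7: the C1–CH3 bond is cut, together with the C5–H bond formed on protonation. This removes both ring-fusion stereocentres and leaves an achiral trienone. The forward step must choose the enantioface at C1 and protonate C5 kinetically, anti to the new methyl.

6 to 3: the C5–C1 and C5–C6 bonds are cut (retro-Buchner), opening both rings to a tolyl diazoketone.

3 to 1: the C4–C5 bond is cut, giving the arylpropanoic acid and a diazomethane equivalent.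

## Other disconnections considered

Alternative 1: The cut removes C5–C1 and C5–C6, that is, C5 is taken out as a carbene inserted into a p-tolyl ring. In the forward sense diazoketone 3 with Rh2(OAc)4 gives, after norcaradiene opening and amine isomerisation, trienone A1.
- In favour: both carbocycles and twelve of the fifteen skeletal carbons appear in one catalytic step from a flat, cheap arene. The C8 methyl is already in place and the para substitution leaves no regiochemical choice.
- Against: A1 is achiral and has one oxygen. None of the six stereocentres and neither O6 nor the C8/C9 oxygen is addressed, so this step cannot organise the endgame.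
- Comparison: as a bond-forming event it is the stronger of the two (two C–C bonds and two rings, against two C–O bonds and one heterocycle). On step economy it is exactly equal, because A1 is compound 6 and the chosen route uses this ring expansion as its step 2. The singlet-oxygen step answers what the ring expansion leaves open: how the diene becomes the cis-1,4-dioxygen pattern. The two are complementary rather than rival.

Alternative 2: The cut is at C7–C8 and C1–C10. Siloxydiene A2 and vinyldiazoacetate A3 would react under Rh2(S-DOSP)4 by cyclopropanation of the enol ether double bond and Cope rearrangement of the divinylcyclopropane to give A4.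
- In favour: the seven-membered ring and the quaternary C1 centre are made in one enantioselective step of a well-charted reaction class. O6 is present as the enol ether, C8=C9 is in the right place, and the C4 ketone is ready for the isopropyl group.
- Against: C8 carries a methoxycarbonyl group where the target has methyl, which costs several redox steps. The Cope step must create a quaternary centre from a fully substituted, electron-poor enone double bond. C5 and C6 remain to be set by reductions whose facial course is open (6α-OH needs hydride from the more hindered β face). A2 itself must be made.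
- Comparison: on the absolute configuration at C1 the alternative is the better plan, since it rests on established catalyst control, whereas step 3 of the chosen route goes beyond precedent. On O6 the plans are equal in that both carry it out of the key step, but the chosen plan also fixes the C6 configuration there. On step economy the alternative is expected to be longer by the ester-to-methyl adjustment and the separate setting of C5 and C6.

Alternative 3: The cut is the C4–O bond, with O4 introduced by C–H functionalisation directed from O6. The N-bromo carbamate A5 would be photolysed; the nitrogen radical abstracts H4 through a seven-membered transition state, the C4 radical takes up bromine, and Ag2CO3 with hydrolysis closes the cyclic carbonate A6.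
- In favour: the regiochemistry of C4 oxygenation follows from the 1,3-relationship to O6, and a tertiary C–H is the ideal bond for abstraction. The isopropyl group could be introduced without adding an organometallic to an enolisable ketone, which is better than step 4 of the chosen route on that point. The carbonate protects O4 and O6 at once.
- Against: the target has the acyl group on O4 and a free O6. A6 must therefore be opened and the two hydroxyls differentiated again, so the hardest acylation would come last, on a substrate that already carries the epoxide. The C4 radical is planar, so the C4 configuration depends on the face preferred in ring closure. Bromine radicals and silver salts act next to an epoxide. C6 and C9 must be oxygenated by other means.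
- Comparison: mechanistically it is about as well founded as the chosen key step, and as a protecting-group device the carbonate is the more elegant. Structurally it solves, in four to five extra operations, what the chosen plan gets from the carbonyl of ketone 9, and it gives no help with the C6/C9 pattern.

Key step: step 8

Remark: daucane numbering is used (C1 angular methyl, C4 isopropyl carbinol, C5 ring-fusion CH, C6 to C10 around the seven-membered ring, C8 bearing methyl; β is the face of the C1 methyl). Compounds 9 to 16 also carry azulene-based names. The phosphoramidite enantiomer in step 3 is chosen so that it leads to (3aR)-9; this sense of induction would be confirmed on the first run.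

## Route

Step 1
Reactants: 1 3-(4-methylphenyl)propanoic acid
Product: 3 1-diazo-4-(4-methylphenyl)butan-2-one, via acid chloride 2 (not isolated)
Conditions: (COCl)2, DMF (cat.), CH2Cl2, 0 °C→rt; evaporate; then TMSCHN2 (2 equiv), THF/MeCN, 0 °C→rt
Reagents that add atoms: trimethylsilyldiazomethane, C[Si](C)(C)C=[N+]=[N-]
Why: Chloride transfer from the Vilsmeier-type intermediate gives the acid chloride, which C-acylates the diazoalkane (Arndt–Eistert-type diazoketone synthesis) with loss of Me3SiCl; the silyl reagent replaces explosive diazomethane.

Step 2
Reactants: 3 1-diazo-4-(4-methylphenyl)butan-2-one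
Product: 6 6-methyl-3,4-dihydroazulen-1(2H)-one, via norcaradiene 4 (not isolated), via 6-methyl-3,8a-dihydroazulen-1(2H)-one 5 (not isolated)
Conditions: Rh2(OAc)4 (1 mol %), CH2Cl2, reflux, slow addition of 3; then Et3N, rt
Reagents that add atoms: none
Why: Intramolecular Buchner reaction: the rhodium carbenoid cyclopropanates the ipso–ortho bond of the tolyl ring to 4, which opens by 6π electrocyclisation to cycloheptatriene 5. Et3N then shifts the doubly activated C5 proton through the extended enolate to C10, giving the conjugated trienone 6; no stereocentre survives.

Step 3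
Reactants: 6 6-methyl-3,4-dihydroazulen-1(2H)-one; 7 trimethylaluminium
Product: 9 (3aR,8aR)-3a,6-dimethyl-3,3a,4,8a-tetrahydroazulen-1(2H)-one, via dimethylaluminium trienolate 8 (not isolated)
Conditions: Cu(OTf)2 (5 mol %), BINOL bis(1-phenylethyl)amine phosphoramidite (10 mol %; axis and amine of unlike configuration, using the enantiomer that gives (3aR)-9), Me3Al, Et2O, −30 °C; then inverse quench into MeOH/aq NH4Cl, −78 °C
Reagents that add atoms: none
Why: Proposed new method: the closest known reaction is the copper–phosphoramidite-catalysed asymmetric conjugate addition of Me3Al to β-substituted cyclic enones, which has not been shown for a fully substituted, cross-conjugated enone such as C4(=O)–C5=C1 of 6; the reasoning is that Me3Al activates the carbonyl, monovalent copper (formed in the flask from Cu(OTf)2) adds oxidatively at C1 to give a trivalent copper enolate that is stabilised here by conjugation with the 6,8-diene, and reductive elimination forms C1–CH3 on the ligand-selected enantioface, C1 being the only conjugate position because the diene hangs on the α-carbon. The cold protic quench then protonates trienolate 8 kinetically at its α-carbon C5 on the face opposite the new methyl, which sets the trans ring fusion and leaves the 6,8-diene out of conjugation with the ketone.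

Step 4
Reactants: 9 (3aR,8aR)-3a,6-dimethyl-3,3a,4,8a-tetrahydroazulen-1(2H)-one; 10 isopropylmagnesium chloride
Product: 11 (3R,3aR,8aR)-6,8a-dimethyl-3-(propan-2-yl)-1,2,3,3a,8,8a-hexahydroazulen-3-ol
Conditions: i-PrMgCl, CeCl3, THF, −78→−40 °C; aq NH4Cl
Reagents that add atoms: none
Why: Organocerium 1,2-addition: the weakly basic, oxophilic cerium reagent adds to the easily enolised β,γ-unsaturated ketone without removing the C5 proton or reducing the carbonyl. Attack comes from the α face, away from the angular C1 methyl and the C5–C6 bond that flank the β face, so the isopropyl group ends α and the hydroxyl β.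

Step 5
Reactants: 12 4-hydroxy-3-methoxybenzoic acid (vanillic acid)
Product: 13 tert-butyldimethylsilyl 4-[(tert-butyldimethylsilyl)oxy]-3-methoxybenzoate
Conditions: TBSCl (2.4 equiv), imidazole, DMF, rt
Reagents that add atoms: tert-butyldimethylsilyl chloride, CC(C)(C)[Si](C)(C)Cl
Why: Imidazole-promoted silylation of both the phenol and the carboxylic acid; the silyl ester is the latent acid chloride and the aryl silyl ether masks the phenol.

Step 6
Reactants: 13 tert-butyldimethylsilyl 4-[(tert-butyldimethylsilyl)oxy]-3-methoxybenzoate
Product: 14 4-[(tert-butyldimethylsilyl)oxy]-3-methoxybenzoyl chloride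
Conditions: (COCl)2, DMF (cat.), CH2Cl2, 0 °C→rt
Reagents that add atoms: oxalyl chloride, O=C(Cl)C(=O)Cl
Why: Silyl esters are converted by oxalyl chloride/DMF into acid chlorides under neutral conditions with release of the silyl chloride, so no HCl reaches the aryl silyl ether.

Step 7
Reactants: 11 (3R,3aR,8aR)-6,8a-dimethyl-3-(propan-2-yl)-1,2,3,3a,8,8a-hexahydroazulen-3-ol; 14 4-[(tert-butyldimethylsilyl)oxy]-3-methoxybenzoyl chloride
Product: 16 (3R,3aR,8aR)-6,8a-dimethyl-3-(propan-2-yl)-1,2,3,3a,8,8a-hexahydroazulen-3-yl 4-[(tert-butyldimethylsilyl)oxy]-3-methoxybenzoate (dauca-6,8-dien-4β-yl ester), via lithium alkoxide 15 (not isolated)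
Conditions: n-BuLi, THF, −78 °C; then 14, −78 °C→rt
Reagents that add atoms: none
Why: Acylation of a preformed tertiary lithium alkoxide by an aroyl chloride, the standard method for hindered tertiary alcohols. It is placed here because 11 has no other hydroxyl, so O6 never needs protection; C4 is not touched and keeps its configuration.

Step 8
Reactants: 16 dauca-6,8-dien-4β-yl 4-[(tert-butyldimethylsilyl)oxy]-3-methoxybenzoate
Product: 17 6α,9α-epidioxydauc-7-en-4β-yl 4-[(tert-butyldimethylsilyl)oxy]-3-methoxybenzoate (2,3-dioxabicyclo[3.2.2]non-8-ene fused to the cyclopentane)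
Conditions: O2, 5,10,15,20-tetraphenylporphyrin (TPP, 1 mol %), visible light, CH2Cl2, −20 °C
Reagents that add atoms: dioxygen, O=O
Why: The excited sensitiser transfers energy to ground-state O2, and the resulting singlet oxygen adds to the diene termini C6 and C9 in a concerted, suprafacial (4+2) cycloaddition, with the double bond moving to C7=C8. The closest known reaction is the photooxygenation of cyclohepta-1,3-dienes to 2,3-dioxabicyclo[3.2.2]non-8-enes. The one new ring, the six-membered 1,2-dioxine, closes in this single cycloaddition event and bridges the seven-membered ring 1,4; the s-cis geometry it needs is enforced by the ring. C6 and C9 are set together: the suprafacial addition makes the two C–O bonds cis to each other, and the face is chosen by the substrate, since the axial C1 methyl overhangs both diene termini on the β face and the β aroyloxy group on C4 adds bulk beside C6, so oxygen enters α. The step needs α over β attack and cycloaddition over the ene reaction at the trisubstituted C8=C9 bond. The first is secured by the β-face shielding and by the absence of a free hydroxyl that could steer oxygen to the β face. The second is secured by the ring-locked s-cis diene, which reacts in the cycloaddition mode much faster than an isolated alkene does in the ene mode. The electron-poor, silylated aryl ester is inert to singlet oxygen.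

Step 9
Reactants: 17 6α,9α-epidioxydauc-7-en-4β-yl 4-[(tert-butyldimethylsilyl)oxy]-3-methoxybenzoate
Product: 18 6α-hydroxy-9-oxodauc-7-en-4β-yl 4-[(tert-butyldimethylsilyl)oxy]-3-methoxybenzoate
Conditions: Et3N, CH2Cl2, 0 °C→rt
Reagents that add atoms: none
Why: Kornblum–DeLaMare rearrangement: the amine removes a proton from a peroxide-bearing carbon while the weak O–O bond breaks, giving ketone and alkoxide. H9 is flanked only by C10H2, whereas H6 sits next to C5 under the β aroyloxy group, so C9 becomes the carbonyl and C6 keeps its α carbinol, whose C–O bond is never broken.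

Step 10
Reactants: 18 6α-hydroxy-9-oxodauc-7-en-4β-yl 4-[(tert-butyldimethylsilyl)oxy]-3-methoxybenzoate
Product: 19 6α-hydroxy-9-[2-(4-methylbenzenesulfonyl)hydrazinylidene]dauc-7-en-4β-yl 4-[(tert-butyldimethylsilyl)oxy]-3-methoxybenzoate
Conditions: TsNHNH2, EtOH, 40 °C
Reagents that add atoms: 4-methylbenzenesulfonohydrazide, Cc1ccc(cc1)S(=O)(=O)NN
Why: Tosylhydrazone condensation of a conjugated ketone; the neutral conditions leave the ester, the silyl ether and the γ-hydroxyl alone.

Step 11
Reactants: 19 6α-hydroxy-9-[2-(4-methylbenzenesulfonyl)hydrazinylidene]dauc-7-en-4β-yl 4-[(tert-butyldimethylsilyl)oxy]-3-methoxybenzoate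
Product: 22 6α-hydroxydauc-8-en-4β-yl 4-[(tert-butyldimethylsilyl)oxy]-3-methoxybenzoate, via boryl hydrazide 20 (not isolated), via allylic diazene 21 (not isolated)
Conditions: catecholborane (3 equiv), CHCl3, 0 °C; then NaOAc·3H2O, reflux
Reagents that add atoms: none
Why: Catecholborane reduction of an α,β-unsaturated tosylhydrazone (alkene synthesis with 1,3-transposition): B–H adds across C=N to give 20 (O6 is borylated in passing and freed on work-up), and acetate triggers loss of p-toluenesulfinate to diazene 21. A retro-ene shift then delivers hydrogen to C7 with loss of N2 and places the double bond at C8=C9; no stereocentre is created and C6 is not involved.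

Step 12
Reactants: 22 6α-hydroxydauc-8-en-4β-yl 4-[(tert-butyldimethylsilyl)oxy]-3-methoxybenzoate
Product: 23 8α,9α-epoxy-6α-hydroxydaucan-4β-yl 4-[(tert-butyldimethylsilyl)oxy]-3-methoxybenzoate
Conditions: VO(acac)2 (5 mol %), t-BuOOH, CH2Cl2, 0 °C→rt
Reagents that add atoms: tert-butyl hydroperoxide, CC(C)(C)OO
Why: Hydroxyl-directed epoxidation of a homoallylic alcohol: the vanadium alkoxide of the 6α hydroxyl delivers the peroxide oxygen to the α face of C8=C9. This is also the sterically open face, the β face lying under the C1 methyl, so C8 and C9 are set with the oxirane α.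

Step 13
Reactants: 23 8α,9α-epoxy-6α-hydroxydaucan-4β-yl 4-[(tert-butyldimethylsilyl)oxy]-3-methoxybenzoate
Product: 24 8α,9α-epoxy-6α-hydroxydaucan-4β-yl 4-hydroxy-3-methoxybenzoate (target)
Conditions: Bu4NF, AcOH, THF, 0 °C
Reagents that add atoms: none
Why: Fluoride cleaves the aryl silyl ether selectively. The acetic acid buffer keeps O6 protonated, so neither a 1,3-acyl shift from O4 nor epoxide opening is set off.

## Compound list

1 | 3-(4-methylphenyl)propanoic acid | Cc1ccc(CCC(=O)O)cc1 | starting material
2 | 3-(4-methylphenyl)propanoyl chloride | Cc1ccc(CCC(=O)Cl)cc1 | intermediate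
3 | 1-diazo-4-(4-methylphenyl)butan-2-one | Cc1ccc(CCC(=O)C=[N+]=[N-])cc1 | intermediate
4 | norcaradiene valence tautomer of 5 (cyclopropane made of the carbene carbon and the former ipso and ortho carbons, fused to the cyclopentanone and the methylcyclohexadiene; racemic) | O=C1CCC23C=CC(C)=CC2C13 | intermediate
5 | 6-methyl-3,8a-dihydroazulen-1(2H)-one (racemic) | O=C1CCC2=CC=C(C)C=CC12 | intermediate
6 | 6-methyl-3,4-dihydroazulen-1(2H)-one | O=C1CCC2=C1C=CC(C)=CC2 | intermediate
7 | trimethylaluminium | C[Al](C)C | starting material
8 | dimethyl{[(8aR)-6,8a-dimethyl-1,2,8,8a-tetrahydroazulen-3-yl]oxy}aluminium | C[Al](C)OC1=C2C=CC(C)=CC[C@@]2(C)CC1 | intermediate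
9 | (3aR,8aR)-3a,6-dimethyl-3,3a,4,8a-tetrahydroazulen-1(2H)-one (trans-fused, 1β-methyl, 5α-H) | O=C1CC[C@]2(C)CC=C(C)C=C[C@H]21 | intermediate
10 | isopropylmagnesium chloride | CC(C)[Mg]Cl | starting material
11 | (3R,3aR,8aR)-6,8a-dimethyl-3-(propan-2-yl)-1,2,3,3a,8,8a-hexahydroazulen-3-ol (dauca-6,8-dien-4β-ol) | O[C@@]1(C(C)C)CC[C@]2(C)CC=C(C)C=C[C@H]21 | intermediate
12 | 4-hydroxy-3-methoxybenzoic acid (vanillic acid) | COc1cc(C(=O)O)ccc1O | starting material
13 | tert-butyldimethylsilyl 4-[(tert-butyldimethylsilyl)oxy]-3-methoxybenzoate | COc1cc(C(=O)O[Si](C)(C)C(C)(C)C)ccc1O[Si](C)(C)C(C)(C)C | intermediate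
14 | 4-[(tert-butyldimethylsilyl)oxy]-3-methoxybenzoyl chloride | COc1cc(C(=O)Cl)ccc1O[Si](C)(C)C(C)(C)C | intermediate
15 | lithium (3R,3aR,8aR)-6,8a-dimethyl-3-(propan-2-yl)-1,2,3,3a,8,8a-hexahydroazulen-3-olate | [Li]O[C@@]1(C(C)C)CC[C@]2(C)CC=C(C)C=C[C@H]21 | intermediate
16 | (3R,3aR,8aR)-6,8a-dimethyl-3-(propan-2-yl)-1,2,3,3a,8,8a-hexahydroazulen-3-yl 4-[(tert-butyldimethylsilyl)oxy]-3-methoxybenzoate | COc1cc(C(=O)O[C@@]2(C(C)C)CC[C@]3(C)CC=C(C)C=C[C@H]32)ccc1O[Si](C)(C)C(C)(C)C | intermediate
17 | 6α,9α-epidioxydauc-7-en-4β-yl 4-[(tert-butyldimethylsilyl)oxy]-3-methoxybenzoate | COc1cc(C(=O)O[C@@]2(C(C)C)CC[C@]3(C)C[C@@H]4OO[C@@H](C=C4C)[C@H]32)ccc1O[Si](C)(C)C(C)(C)C | intermediate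
18 | 6α-hydroxy-9-oxodauc-7-en-4β-yl 4-[(tert-butyldimethylsilyl)oxy]-3-methoxybenzoate | COc1cc(C(=O)O[C@@]2(C(C)C)CC[C@]3(C)CC(=O)C(C)=C[C@H](O)[C@H]32)ccc1O[Si](C)(C)C(C)(C)C | intermediate
19 | 6α-hydroxy-9-[2-(4-methylbenzenesulfonyl)hydrazinylidene]dauc-7-en-4β-yl 4-[(tert-butyldimethylsilyl)oxy]-3-methoxybenzoate (C=N geometry not fixed) | COc1cc(C(=O)O[C@@]2(C(C)C)CC[C@]3(C)CC(=NNS(=O)(=O)c4ccc(C)cc4)C(C)=C[C@H](O)[C@H]32)ccc1O[Si](C)(C)C(C)(C)C | intermediate
20 | 9-[1-(1,3,2-benzodioxaborol-2-yl)-2-(4-methylbenzenesulfonyl)hydrazinyl]-6α-(1,3,2-benzodioxaborol-2-yloxy)dauc-7-en-4β-yl 4-[(tert-butyldimethylsilyl)oxy]-3-methoxybenzoate (either configuration at C9, which is lost in the next event) | COc1cc(C(=O)O[C@@]2(C(C)C)CC[C@]3(C)CC(N(B4Oc5ccccc5O4)NS(=O)(=O)c4ccc(C)cc4)C(C)=C[C@H](OB4Oc5ccccc5O4)[C@H]32)ccc1O[Si](C)(C)C(C)(C)C | intermediate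
21 | 9-diazenyl-6α-hydroxydauc-7-en-4β-yl 4-[(tert-butyldimethylsilyl)oxy]-3-methoxybenzoate (either configuration at C9) | COc1cc(C(=O)O[C@@]2(C(C)C)CC[C@]3(C)CC(N=N)C(C)=C[C@H](O)[C@H]32)ccc1O[Si](C)(C)C(C)(C)C | intermediate
22 | 6α-hydroxydauc-8-en-4β-yl 4-[(tert-butyldimethylsilyl)oxy]-3-methoxybenzoate | COc1cc(C(=O)O[C@@]2(C(C)C)CC[C@]3(C)CC=C(C)C[C@H](O)[C@H]32)ccc1O[Si](C)(C)C(C)(C)C | intermediate
23 | 8α,9α-epoxy-6α-hydroxydaucan-4β-yl 4-[(tert-butyldimethylsilyl)oxy]-3-methoxybenzoate | COc1cc(C(=O)O[C@@]2(C(C)C)CC[C@]3(C)C[C@@H]4O[C@]4(C)C[C@H](O)[C@H]32)ccc1O[Si](C)(C)C(C)(C)C | intermediate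
24 | 8α,9α-epoxy-6α-hydroxydaucan-4β-yl 4-hydroxy-3-methoxybenzoate (1β-methyl, 5α-H, 4α-isopropyl) | COc1cc(C(=O)O[C@@]2(C(C)C)CC[C@]3(C)C[C@@H]4O[C@]4(C)C[C@H](O)[C@H]32)ccc1O | target

## Step count and least certain steps

Total: 13 steps (11 in the main line, 2 for acid chloride 14). Longest linear sequence: 11 steps from 1 to 24 (steps 1 to 4 and 7 to 13).

Step 3 (conjugate methylation, beyond precedent). The most likely failures are stalling of the copper addition at the fully substituted β-carbon, weak enantioface discrimination by a ligand developed for less substituted enones, and drift of the C5 proton into conjugation or to the cis fusion during work-up. The fallback sets out from 6 and uses known chemistry. Stoichiometric Me2CuLi with Me3SiCl (THF, −78 °C), the long-established way of placing an angular methyl on a fully substituted bicyclic enone, would give the racemic trimethylsilyl trienol ether F1. MeLi would regenerate the enolate, and a cold aqueous NH4Cl quench would protonate it kinetically at C5, giving the racemic trans ketone, that is 9 together with its mirror image (3aS,8aS)-ketone F2. Preparative chromatography on a chiral stationary phase would return enantiopure 9 to the route.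

Step 8 (key step). The likely failures are erosion of facial selectivity, because the α isopropyl group at C4 also lies near C6, and diversion into the ene pathway at the trisubstituted alkene. The fallback sets out from 16 and builds the two C–O bonds one after the other:
- Buffered m-chloroperbenzoic acid (NaHCO3, CH2Cl2, −20 °C) would epoxidise the more electron-rich C8=C9 bond, which lies directly under the C1 methyl, from the α face to give 8α,9α-epoxydauc-6-en-4β-yl ester F3.
- Pd(PPh3)4 (zerovalent palladium) with acetic acid would ionise the allylic C8–O bond with inversion and add acetate at C6 anti to the metal, giving the cis-1,4 product 6α-acetoxy-9α-hydroxydauc-7-en-4β-yl ester F4.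
- Reductive 1,3-transposition of the C9 allylic alcohol (2-nitrobenzenesulfonylhydrazide, PPh3, diethyl azodicarboxylate, −30 °C→rt) would move the double bond to C8=C9 and give 6α-acetoxydauc-8-en-4β-yl ester F5.
- i-Bu2AlH at −78 °C would remove the unhindered acetate in preference to the crowded tertiary aryl ester and return the sequence to 22.
The same facial question arises in the epoxidation, but there it is decided at C8/C9 only, where the methyl shielding is strongest.

Step 7 (acylation of the tertiary alkoxide). The likely failures are incomplete acyl transfer because of crowding by the isopropyl group and the ring fusion, and silyl migration from the aryl silyl ether to the alkoxide. The fallback sets out from 11 and forms the aryl–carbonyl bond instead of the O–acyl bond. The lithium alkoxide would be trapped with the small electrophile 1,1'-carbonyldiimidazole as the imidazole-1-carboxylate F6. Separately, commercial 4-bromo-2-methoxyphenol would be silylated to (4-bromo-2-methoxyphenoxy)(tert-butyl)dimethylsilane F7 and converted by bromine–magnesium exchange (i-PrMgCl·LiCl) into the arylmagnesium chloride F8. Addition of F8 to F6 at low temperature would give 16; the hindered tertiary ester resists a second addition.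

Step 9 (Kornblum–DeLaMare rearrangement). The likely failures are proton abstraction at C6 instead of C9 and onward isomerisation of the γ-hydroxy enone to the 1,4-diketone. The fallback sets out from 17 and avoids base. Thiourea in methanol would reduce the O–O bond to the cis-6α,9α-dihydroxydauc-7-en-4β-yl ester F9. Reductive 1,3-transposition with 2-nitrobenzenesulfonylhydrazide under Mitsunobu conditions would engage the less encumbered C9 hydroxyl and give 22 directly, which also saves steps 10 and 11. Here the selection rests on the accessibility of an oxygen to a bulky phosphonium reagent and not on that of a C–H bond to a small base.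

## Further compounds

F1 | step 3 | racemic trimethyl[(6,8a-dimethyl-1,2,8,8a-tetrahydroazulen-3-yl)oxy]silane | C[Si](C)(C)OC1=C2C=CC(C)=CCC2(C)CC1
F2 | step 3 | (3aS,8aS)-3a,6-dimethyl-3,3a,4,8a-tetrahydroazulen-1(2H)-one (mirror image of 9) | O=C1CC[C@@]2(C)CC=C(C)C=C[C@@H]21
F3 | step 8 | 8α,9α-epoxydauc-6-en-4β-yl 4-[(tert-butyldimethylsilyl)oxy]-3-methoxybenzoate | COc1cc(C(=O)O[C@@]2(C(C)C)CC[C@]3(C)C[C@@H]4O[C@]4(C)C=C[C@H]32)ccc1O[Si](C)(C)C(C)(C)C
F4 | step 8 | 6α-acetoxy-9α-hydroxydauc-7-en-4β-yl 4-[(tert-butyldimethylsilyl)oxy]-3-methoxybenzoate | COc1cc(C(=O)O[C@@]2(C(C)C)CC[C@]3(C)C[C@H](O)C(C)=C[C@H](OC(C)=O)[C@H]32)ccc1O[Si](C)(C)C(C)(C)C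
F5 | step 8 | 6α-acetoxydauc-8-en-4β-yl 4-[(tert-butyldimethylsilyl)oxy]-3-methoxybenzoate | COc1cc(C(=O)O[C@@]2(C(C)C)CC[C@]3(C)CC=C(C)C[C@H](OC(C)=O)[C@H]32)ccc1O[Si](C)(C)C(C)(C)C
F6 | step 7 | (3R,3aR,8aR)-6,8a-dimethyl-3-(propan-2-yl)-1,2,3,3a,8,8a-hexahydroazulen-3-yl 1H-imidazole-1-carboxylate | O=C(O[C@@]1(C(C)C)CC[C@]2(C)CC=C(C)C=C[C@H]21)n1ccnc1
F7 | step 7 | (4-bromo-2-methoxyphenoxy)(tert-butyl)dimethylsilane | COc1cc(Br)ccc1O[Si](C)(C)C(C)(C)C
F8 | step 7 | {4-[(tert-butyldimethylsilyl)oxy]-3-methoxyphenyl}magnesium chloride | COc1cc([Mg]Cl)ccc1O[Si](C)(C)C(C)(C)C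
F9 | step 9 | 6α,9α-dihydroxydauc-7-en-4β-yl 4-[(tert-butyldimethylsilyl)oxy]-3-methoxybenzoate | COc1cc(C(=O)O[C@@]2(C(C)C)CC[C@]3(C)C[C@H](O)C(C)=C[C@H](O)[C@H]32)ccc1O[Si](C)(C)C(C)(C)C
A1 | alternative 1 | 6-methyl-3,4-dihydroazulen-1(2H)-one (identical with 6) | O=C1CCC2=C1C=CC(C)=CC2
A2 | alternative 2 | 2-{1-[(tert-butyldimethylsilyl)oxy]ethenyl}-3-methylcyclopent-2-en-1-one | C=C(O[Si](C)(C)C(C)(C)C)C1=C(C)CCC1=O
A3 | alternative 2 | methyl 2-diazobut-3-enoate | C=CC(=[N+]=[N-])C(=O)OC
A4 | alternative 2 | methyl (8aR)-4-[(tert-butyldimethylsilyl)oxy]-8a-methyl-3-oxo-1,2,3,5,8,8a-hexahydroazulene-6-carboxylate | O=C1CC[C@]2(C)CC=C(C(=O)OC)CC(O[Si](C)(C)C(C)(C)C)=C21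
A5 | alternative 3 | 8α,9α-epoxy-4α-isopropyl-daucan-6α-yl N-bromo-N-(2,2,2-trifluoroethyl)carbamate (C4–H, no oxygen at C4) | CC(C)[C@@H]1CC[C@]2(C)C[C@@H]3O[C@]3(C)C[C@H](OC(=O)N(Br)CC(F)(F)F)[C@H]21
A6 | alternative 3 | 4,6-cyclic carbonate of 8α,9α-epoxydaucane-4β,6α-diol | O=C1O[C@@]2(C(C)C)CC[C@]3(C)C[C@@H]4O[C@]4(C)C[C@H](O1)[C@H]32
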